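**Assumption:** the target SMILES carries no stereodescriptor and the molecule has no stereogenic centre. The 18-membered cyclophane is taken as conformationally mobile (no stable planar chirality), so no enantiocontrol is required.

## Retrosynthetic overview

1. The last ring closed is the 18-membered macrocycle, through the diaryl ether bond between ring A (the methoxy-hydroxy arene) and the oxygen of ring B (the meta-bridged arene). The ring-B phenoxide adds to C3 of a ring-A quinone monoketal, and loss of MeOH rearomatises ring A.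
2. Enabling feature: ring A is a 4-methoxyphenol whose aryloxy carbon (C3) lies between the OMe carbon (C4) and the carbon bearing the benzylic CH2 (C2). With that CH2 temporarily a ketone, C3 of the 4,4-dimethoxydienone is the β-carbon of an alkylidene-1,3-dicarbonyl.
3. The seco chain is built from four preformed arenes: Chan–Lam etherification (C–O–D), B-alkyl Suzuki coupling (B–CH2CH2–C), and Pd α-arylation of an acetophenone (D–CH2–CO–A).
4. The closing step removes the ketone (to CH2) and the ring-C PMB group together.

Key step: step 10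

## Route

Step 1
Reactants: 1 3-vinylphenol
Product: 2 triisopropyl(3-vinylphenoxy)silane
Conditions: TIPSCl, imidazole, DMF, rt
Reagents that add atoms: triisopropylsilyl chloride, CC(C)[Si](Cl)(C(C)C)C(C)C
Why: Standard phenol silylation; the hindered TIPS ether should survive the basic cross-couplings and the later oxidation until fluoride is applied.

Step 2
Reactants: 3 5-bromo-2-hydroxybenzaldehyde
Product: 4 5-bromo-2-[(4-methoxybenzyl)oxy]benzaldehyde
Conditions: PMBCl, K2CO3, DMF, 50 °C
Reagents that add atoms: 4-methoxybenzyl chloride, COc1ccc(CCl)cc1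
Why: Williamson etherification of an acidic salicylaldehyde phenol.

Step 3
Reactants: 4 5-bromo-2-[(4-methoxybenzyl)oxy]benzaldehyde
Product: 6 5-bromo-2-[(4-methoxybenzyl)oxy]phenol, via aryl formate 5 (not isolated)
Conditions: mCPBA, CH2Cl2, rt; then K2CO3 (cat.), MeOH, rt
Reagents that add atoms: meta-chloroperoxybenzoic acid, OOC(=O)c1cccc(Cl)c1
Why: Baeyer–Villiger (Dakin-type) oxidation with aryl migration favoured by the ortho-alkoxy group, followed by methanolysis of the formate; this places the new phenol meta to Br and ortho to OPMB.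

Step 4
Reactants: 6 5-bromo-2-[(4-methoxybenzyl)oxy]phenol; 7 4-chlorophenylboronic acid
Product: 8 4-bromo-2-(4-chlorophenoxy)-1-[(4-methoxybenzyl)oxy]benzene
Conditions: Cu(OAc)2 (20 mol %), pyridine, 4 Å MS, CH2Cl2, O2 (1 atm), rt
Reagents that add atoms: none
Why: Chan–Lam–Evans O-arylation forms the C–O–D diaryl ether at room temperature and leaves both aryl halides untouched.

Step 5
Reactants: 2 triisopropyl(3-vinylphenoxy)silane; 8 4-bromo-2-(4-chlorophenoxy)-1-[(4-methoxybenzyl)oxy]benzene
Product: 10 [3-(2-{3-(4-chlorophenoxy)-4-[(4-methoxybenzyl)oxy]phenyl}ethyl)phenoxy]triisopropylsilane, via B-alkyl-9-BBN adduct 9 (not isolated)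
Conditions: 9-BBN, THF, 0 °C to rt; then 8, Pd(dppf)Cl2 (5 mol %), aq. K3PO4, THF/DMF, 60 °C
Reagents that add atoms: none
Why: Anti-Markovnikov hydroboration followed by B-alkyl Suzuki–Miyaura coupling gives the bibenzyl directly at the saturated level; Pd/dppf should insert into C–Br and leave C–Cl.

Step 6
Reactants: 11 1-(2-hydroxy-5-methoxyphenyl)ethanone
Product: 12 1-[5-methoxy-2-(methoxymethoxy)phenyl]ethanone
Conditions: MOMCl, i-Pr2NEt, CH2Cl2, 0 °C to reflux
Reagents that add atoms: chloromethyl methyl ether, COCCl
Why: MOM protection removes the acidic chelated phenol so that the ketone enolate can be arylated cleanly.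

Step 7
Reactants: 10 [3-(2-{3-(4-chlorophenoxy)-4-[(4-methoxybenzyl)oxy]phenyl}ethyl)phenoxy]triisopropylsilane; 12 1-[5-methoxy-2-(methoxymethoxy)phenyl]ethanone
Product: 13 1-[5-methoxy-2-(methoxymethoxy)phenyl]-2-{4-[2-[(4-methoxybenzyl)oxy]-5-(2-{3-[(triisopropylsilyl)oxy]phenyl}ethyl)phenoxy]phenyl}ethanone
Conditions: Pd2(dba)3 (2.5 mol %), XPhos (10 mol %), K3PO4, toluene, 100 °C (12 in slight excess)
Reagents that add atoms: none
Why: Buchwald–Hartwig α-arylation of a methyl ketone with an aryl chloride; the bulky biarylphosphine should favour mono-arylation and the mild phosphate base should spare the silyl ether.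

Step 8
Reactants: 13 MOM-protected seco ketone
Product: 14 1-(2-hydroxy-5-methoxyphenyl)-2-{4-[2-[(4-methoxybenzyl)oxy]-5-(2-{3-[(triisopropylsilyl)oxy]phenyl}ethyl)phenoxy]phenyl}ethanone
Conditions: PPTS, MeOH/THF, 45 °C
Reagents that add atoms: none
Why: Mild acid transacetalisation cleaves the ortho-acyl aryl MOM ether (as dimethoxymethane) and should leave the PMB and TIPS aryl ethers intact.

Step 9
Reactants: 14 seco phenol
Product: 15 4,4-dimethoxy-2-({4-[2-[(4-methoxybenzyl)oxy]-5-(2-{3-[(triisopropylsilyl)oxy]phenyl}ethyl)phenoxy]phenyl}acetyl)cyclohexa-2,5-dien-1-one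
Conditions: PhI(OAc)2 (1.1 equiv), MeOH, 0 °C, short reaction time; filtration through Et3N-deactivated silica, used at once
Reagents that add atoms: methanol, CO
Why: Hypervalent-iodine oxidative dearomatisation of a para-methoxyphenol in methanol gives the quinone monoketal; the other arenes are ethers and are not oxidised under these conditions.

Step 10
Reactants: 15 acyl quinone monoketal
Product: 18 macrocyclic ketone (ring A: free OH and OMe; ring C: PMB ether), via free ring-B phenol 16 (not isolated), via conjugate adduct 17 (not isolated)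
Conditions: slow addition (syringe pump) of 15 to TBAF (1.2 equiv, dried over 4 Å MS), THF, final ca. 1 mM, 0 °C to rt; then TsOH·H2O (1.5 equiv), 4 Å MS, rt
Reagents that add atoms: none
Why: Proposed new method: fluoride unmasks the ring-B phenoxide of 16, which adds in an 18-endo-trig oxa-Michael fashion to C3 of the 2-acyl quinone monoketal to give the β-diketone enolate 17, and acid then ionises the allylic ketal so that loss of MeOH (C3–H and one C4–OMe) rearomatises ring A. The closest known reaction type is the conjugate addition–elimination of heteroatom and carbon nucleophiles to quinone monoketals, which gives 3-substituted 4-methoxyphenols, together with phenoxide SNAr macroetherification of activated arenes; the new element is an aryloxide closing a macrocyclic diaryl ether in this way. The only ring closed is the 18-membered macrocycle, through the ring-A C3–O bond, and no stereocentre survives because the two sp3 centres of 17 are destroyed on aromatisation. The step needs C3 over C5 regioselectivity, which the temporary benzylic ketone secures: only C3 is β to two carbonyl groups and only attack there gives a stabilised 1,3-dicarbonyl enolate, while the sites of the acid-mode SN2' pathway are blocked (C2) or remote (C6). Cyclisation over oligomerisation is secured by slow addition into dilute fluoride, and adducts that cannot aromatise can revert. In one operation the step should form the most hindered diaryl ether, close the macrocycle and deliver ring A with its OMe (from the ketal) and free OH (from the dienone carbonyl) already differentiated.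

Step 11
Reactants: 18 macrocyclic ketone
Product: 19 CNP0179896.0 (target)
Conditions: Et3SiH (6 equiv), TFA/CH2Cl2 (1:4), 0 °C to rt
Reagents that add atoms: none
Why: Ionic hydrogenation reduces the ortho-hydroxy, ortho-aryloxy aryl ketone to CH2 through an oxygen-stabilised benzylic cation, while TFA cleaves the PMB ether and the silane traps the PMB cation as 4-methylanisole.

## Compound list

1 | 3-vinylphenol | Oc1cccc(C=C)c1 | starting material
2 | triisopropyl(3-vinylphenoxy)silane | C=Cc1cccc(O[Si](C(C)C)(C(C)C)C(C)C)c1 | intermediate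
3 | 5-bromo-2-hydroxybenzaldehyde | O=Cc1cc(Br)ccc1O | starting material
4 | 5-bromo-2-[(4-methoxybenzyl)oxy]benzaldehyde | COc1ccc(COc2ccc(Br)cc2C=O)cc1 | intermediate
5 | 5-bromo-2-[(4-methoxybenzyl)oxy]phenyl formate (not isolated) | COc1ccc(COc2ccc(Br)cc2OC=O)cc1 | intermediate
6 | 5-bromo-2-[(4-methoxybenzyl)oxy]phenol | COc1ccc(COc2ccc(Br)cc2O)cc1 | intermediate
7 | 4-chlorophenylboronic acid | OB(O)c1ccc(Cl)cc1 | starting material
8 | 4-bromo-2-(4-chlorophenoxy)-1-[(4-methoxybenzyl)oxy]benzene | COc1ccc(COc2ccc(Br)cc2Oc2ccc(Cl)cc2)cc1 | intermediate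
9 | 9-{2-[3-(triisopropylsilyloxy)phenyl]ethyl}-9-borabicyclo[3.3.1]nonane (not isolated) | CC(C)[Si](Oc1cccc(CCB2C3CCCC2CCC3)c1)(C(C)C)C(C)C | intermediate
10 | [3-(2-{3-(4-chlorophenoxy)-4-[(4-methoxybenzyl)oxy]phenyl}ethyl)phenoxy]triisopropylsilane | COc1ccc(COc2ccc(CCc3cccc(O[Si](C(C)C)(C(C)C)C(C)C)c3)cc2Oc2ccc(Cl)cc2)cc1 | intermediate
11 | 1-(2-hydroxy-5-methoxyphenyl)ethanone | COc1ccc(O)c(c1)C(C)=O | starting material
12 | 1-[5-methoxy-2-(methoxymethoxy)phenyl]ethanone | COCOc1ccc(OC)cc1C(C)=O | intermediate
13 | MOM-protected seco ketone | COCOc1ccc(OC)cc1C(=O)Cc1ccc(cc1)Oc1cc(CCc2cccc(O[Si](C(C)C)(C(C)C)C(C)C)c2)ccc1OCc1ccc(OC)cc1 | intermediate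
14 | seco phenol (ring A free OH, ring B OTIPS, ring C OPMB) | COc1ccc(O)c(c1)C(=O)Cc1ccc(cc1)Oc1cc(CCc2cccc(O[Si](C(C)C)(C(C)C)C(C)C)c2)ccc1OCc1ccc(OC)cc1 | intermediate
15 | 2-acyl-4,4-dimethoxycyclohexa-2,5-dienone (quinone monoketal) | COC1(OC)C=CC(=O)C(=C1)C(=O)Cc1ccc(cc1)Oc1cc(CCc2cccc(O[Si](C(C)C)(C(C)C)C(C)C)c2)ccc1OCc1ccc(OC)cc1 | intermediate
16 | desilylated quinone monoketal, free ring-B phenol (not isolated) | COC1(OC)C=CC(=O)C(=C1)C(=O)Cc1ccc(cc1)Oc1cc(CCc2cccc(O)c2)ccc1OCc1ccc(OC)cc1 | intermediate
17 | macrocyclic oxa-Michael adduct, 3-aryloxy-4,4-dimethoxycyclohex-5-enone, transient stereocentres undefined (not isolated) | COC1(OC)C=CC(=O)C2C1Oc1cccc(c1)CCc1ccc(OCc3ccc(OC)cc3)c(c1)Oc1ccc(cc1)CC2=O | intermediate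
18 | macrocyclic ketone, ring-C PMB ether | COc1ccc(O)c2c1Oc1cccc(c1)CCc1ccc(OCc3ccc(OC)cc3)c(c1)Oc1ccc(cc1)CC2=O | intermediate
19 | CNP0179896.0 | COc1ccc(O)c2c1Oc1cccc(c1)CCc1ccc(O)c(c1)Oc1ccc(cc1)CC2 | target

## Summary

Total step count: 11. Longest linear sequence: 9 steps (steps 2, 3, 4, 5, 7, 8, 9, 10, 11 from compound 3).

## Steps most likely to fail

**Step 10 (proposed method).** The phenoxide may attack C5 instead of C3, the chain may oligomerise, or the ketal may hydrolyse instead of losing methanol, which would cost the methyl group. The fallback is a known SNAr macroetherification. It sets out from 10 and commercial 3-fluoro-4-methoxyphenol. The phenol is protected (MOMCl, i-Pr2NEt) as 2-fluoro-1-methoxy-4-(methoxymethoxy)benzene F1. Directed ortho-lithiation between F and OMOM (s-BuLi, THF, −78 °C) and quenching with N-methoxy-N-methylacetamide gives 1-[2-fluoro-3-methoxy-6-(methoxymethoxy)phenyl]ethanone F2. α-Arylation of F2 with 10 under the step 7 conditions gives the fluoro seco ketone F3, and TBAF liberates the ring-B phenol F4. Cs2CO3 in DMF at high dilution and 90–110 °C should then close the ring by displacement of the ketone-activated fluoride, giving the MOM-protected macrocyclic ketone F5. PPTS/MeOH as in step 8 returns the route at 18.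

**Step 9.** The doubly activated dienone may add methanol or decompose during oxidation and handling. The fallback avoids the monoketal. It sets out from 14: PhI(OAc)2 in MeCN/H2O should give the 2-acyl-1,4-benzoquinone F6 by oxidative demethylation. Fluoride-triggered conjugate addition of the ring-B phenoxide at the doubly activated C3 (slow addition, then Na2S2O4 work-up to return any over-oxidised material) would give the macrocyclic acylhydroquinone F7. MeI/K2CO3 in acetone methylates only the non-chelated OH, the one next to the aryloxy group, and returns the route at 18.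

**Step 11.** Deoxygenation of the hindered ketone may stop short, or the PMB cation may alkylate the electron-rich rings. The fallback separates hydride reduction from hydrogenolysis. It sets out from 18: NaBH4 in MeOH/THF gives the racemic macrocyclic benzylic alcohol F8. H2 over Pd(OH)2/C in EtOAc/AcOH then cleaves both the ortho-hydroxybenzylic C–OH bond and the PMB ether, arriving at 19.

## Further compounds

F1 | step 10 | 2-fluoro-1-methoxy-4-(methoxymethoxy)benzene | COCOc1ccc(OC)c(F)c1
F2 | step 10 | 1-[2-fluoro-3-methoxy-6-(methoxymethoxy)phenyl]ethanone | COCOc1ccc(OC)c(F)c1C(C)=O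
F3 | step 10 | fluoro seco ketone (ring A F/OMOM, ring B OTIPS, ring C OPMB) | COCOc1ccc(OC)c(F)c1C(=O)Cc1ccc(cc1)Oc1cc(CCc2cccc(O[Si](C(C)C)(C(C)C)C(C)C)c2)ccc1OCc1ccc(OC)cc1
F4 | step 10 | fluoro seco ketone with free ring-B phenol | COCOc1ccc(OC)c(F)c1C(=O)Cc1ccc(cc1)Oc1cc(CCc2cccc(O)c2)ccc1OCc1ccc(OC)cc1
F5 | step 10 | MOM-protected macrocyclic ketone | COCOc1ccc(OC)c2c1C(=O)Cc1ccc(cc1)Oc1cc(ccc1OCc1ccc(OC)cc1)CCc1cccc(c1)O2
F6 | step 9 | 2-acyl-1,4-benzoquinone seco compound (ring B OTIPS, ring C OPMB) | O=C1C=CC(=O)C(=C1)C(=O)Cc1ccc(cc1)Oc1cc(CCc2cccc(O[Si](C(C)C)(C(C)C)C(C)C)c2)ccc1OCc1ccc(OC)cc1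
F7 | step 9 | macrocyclic acylhydroquinone, ring-C PMB ether | Oc1ccc(O)c2c1Oc1cccc(c1)CCc1ccc(OCc3ccc(OC)cc3)c(c1)Oc1ccc(cc1)CC2=O
F8 | step 11 | racemic macrocyclic benzylic alcohol, ring-C PMB ether | COc1ccc(O)c2c1Oc1cccc(c1)CCc1ccc(OCc3ccc(OC)cc3)c(c1)Oc1ccc(cc1)CC2O
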